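**Plan**

1. The side chain is numbered C1′ (benzylic) to C17′ and the resorcinol is ring A. The retrosynthesis removes the O-protecting groups, then cuts C9′–C10′. Fragment 1 (ring A plus C1′–C9′) is cut at C8′–C9′ (one-carbon alkyne homologation) and at ring A–C1′ (Sonogashira). Fragment 2 (C10′–C17′) is cut at C10′–C11′ (ylide carbon) and C13′–C14′ (acetylide opening of epichlorohydrin).
2. Forward: but-1-yne and (R)-epichlorohydrin give a chlorohydrin, then the Z-alkene, the vinyl carbinol, its silyl ether and the primary pinacol boronic ester (5 steps). 5-Bromoresorcinol and oct-7-yn-1-ol give the E-alkenyl iodide (6 steps). The two are joined, and one acid step removes all protecting groups.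
3. Enabling feature: C9′ is an sp2 carbon of the Z-1,2-disubstituted alkene C8′=C9′ and is bonded to the primary sp3 carbon C10′, which is not a stereocentre and lies 1,3 to O12′. C10′ can therefore migrate from boron to C9′ of an E-alkenylboronate, and anti elimination of boron and iodine turns E into Z. One event makes the bond and the alkene geometry, and the boron helper leaves in the same step.
4. Stereochemistry: C12′ (S) is the stereocentre of (R)-epichlorohydrin and no bond to it is ever broken (the R/S label changes only through CIP priorities). Z at C14′=C15′ comes from Lindlar semi-hydrogenation. Z at C8′=C9′ comes from the stereospecific key step, whose E input is set by syn hydrozirconation.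
5. Protection: MOM ethers on ring A and TBS on O12′.

Key step: step 12

Assumption: the target is read as 5-[(8Z,12S,14Z)-12-hydroxyheptadeca-8,14-dien-1-yl]benzene-1,3-diol, and compounds 1, 2, 11 and 13 are taken as commercial.

**Route**

Step 1
Reactants: 1 but-1-yne; 2 (R)-epichlorohydrin
Product: 4 (2R)-1-chlorohept-4-yn-2-ol, via lithium but-1-yn-1-ide 3 (not isolated)
Conditions: 1, n-BuLi, THF, −78 °C; BF3·OEt2; then 2, −78 °C
Reagents that add atoms: none
Why: BF3-mediated alkynylation of an epoxide (Yamaguchi–Hirao reaction): acetylide 3 should open the activated oxirane of 2 by SN2 at its unsubstituted CH2 faster than it displaces the primary chloride, so the stereocentre of 2 is carried over untouched and becomes C12′.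

Step 2
Reactants: 4 (2R)-1-chlorohept-4-yn-2-ol
Product: 5 (2R,4Z)-1-chlorohept-4-en-2-ol
Conditions: H2 (1 atm), Pd/CaCO3 poisoned with Pb(OAc)2 (Lindlar catalyst), quinoline, EtOAc, rt
Reagents that add atoms: none
Why: Lindlar semi-hydrogenation should deliver both hydrogens to the same face of the alkyne and stop at the Z-alkene (C14′=C15′) under quinoline poisoning, while the alkyl chloride and the carbinol are inert.

Step 3
Reactants: 5 (2R,4Z)-1-chlorohept-4-en-2-ol
Product: 8 (3R,5Z)-octa-1,5-dien-3-ol, via epoxide 6 (not isolated), via sulfonium alkoxide 7 (not isolated)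
Conditions: Me3S+ I− (4 equiv), n-BuLi (4 equiv), THF, −10 °C; then 5, −10 °C → rt
Reagents that add atoms: trimethylsulfonium iodide, C[S+](C)C.[I-]
Why: Sulfonium-ylide one-carbon homologation of an epoxide to an allylic alcohol: excess dimethylsulfonium methylide should first close the chlorohydrin to 6, open it at the terminal CH2 to 7 and then, after deprotonation of a methyl group on sulfur, expel dimethyl sulfide by intramolecular syn elimination, none of which touches a bond at C12′.

Step 4
Reactants: 8 (3R,5Z)-octa-1,5-dien-3-ol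
Product: 9 tert-butyldimethyl{[(3R,5Z)-octa-1,5-dien-3-yl]oxy}silane
Conditions: TBSCl, imidazole, DMF, rt
Reagents that add atoms: tert-butyldimethylsilyl chloride, CC(C)(C)[Si](C)(C)Cl
Why: Standard silylation of a secondary alcohol, needed because a free hydroxyl would consume pinacolborane in step 5 and the organolithium in step 12.

Step 5
Reactants: 9 tert-butyldimethyl{[(3R,5Z)-octa-1,5-dien-3-yl]oxy}silane
Product: 10 tert-butyldimethyl{[(3S,5Z)-1-(4,4,5,5-tetramethyl-1,3,2-dioxaborolan-2-yl)oct-5-en-3-yl]oxy}silane
Conditions: HBpin, [Ir(cod)Cl]2 (cat.), dppm (cat.), CH2Cl2, rt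
Reagents that add atoms: pinacolborane, CC1(C)OBOC1(C)C
Why: Iridium-catalysed hydroboration with pinacolborane should place boron on the terminal carbon (C10′) of the monosubstituted alkene only, since the catalyst discriminates strongly against the 1,2-disubstituted Z-alkene, and it leaves C12′ unchanged.

Step 6
Reactants: 11 5-bromobenzene-1,3-diol
Product: 12 1-bromo-3,5-bis(methoxymethoxy)benzene
Conditions: MOMCl, i-Pr2NEt, CH2Cl2, 0 °C → rt
Reagents that add atoms: chloromethyl methyl ether, COCCl
Why: Alkylation of both phenols gives MOM acetals that should withstand the bases, organometallic reagents and iodine of the later steps and fall off in acid at the end.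

Step 7
Reactants: 12 1-bromo-3,5-bis(methoxymethoxy)benzene; 13 oct-7-yn-1-ol
Product: 14 8-[3,5-bis(methoxymethoxy)phenyl]oct-7-yn-1-ol
Conditions: Pd(PPh3)2Cl2 (cat.), CuI (cat.), Et3N, 70 °C
Reagents that add atoms: none
Why: Sonogashira coupling should join ring A to C1′, the bromide being meta to both alkoxy groups and therefore not deactivated, and the free primary alcohol being tolerated.

Step 8
Reactants: 14 8-[3,5-bis(methoxymethoxy)phenyl]oct-7-yn-1-ol
Product: 15 8-[3,5-bis(methoxymethoxy)phenyl]octan-1-ol
Conditions: H2 (1 atm), Pd/C, EtOAc, rt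
Reagents that add atoms: none
Why: Heterogeneous hydrogenation should saturate the aryl alkyne at C1′–C2′ under neutral conditions that leave the MOM acetals and ring A untouched.

Step 9
Reactants: 15 8-[3,5-bis(methoxymethoxy)phenyl]octan-1-ol
Product: 16 8-[3,5-bis(methoxymethoxy)phenyl]octanal
Conditions: TEMPO (cat.), PhI(OAc)2, CH2Cl2, rt
Reagents that add atoms: none
Why: TEMPO-catalysed oxidation with PhI(OAc)2 should stop at the aldehyde and is mild enough for the acetals and the electron-rich ring.

Step 10
Reactants: 16 8-[3,5-bis(methoxymethoxy)phenyl]octanal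
Product: 17 1,3-bis(methoxymethoxy)-5-(non-8-yn-1-yl)benzene
Conditions: dimethyl (1-diazo-2-oxopropyl)phosphonate, K2CO3, MeOH, 0 °C → rt
Reagents that add atoms: dimethyl (1-diazo-2-oxopropyl)phosphonate (Ohira–Bestmann reagent), CC(=O)C(=[N+]=[N-])P(=O)(OC)OC
Why: Ohira–Bestmann (Seyferth–Gilbert) homologation should turn the aldehyde carbon C8′ into an alkyne carbon and add C9′ from the diazo carbon under carbonate conditions that the MOM ethers tolerate.

Step 11
Reactants: 17 1,3-bis(methoxymethoxy)-5-(non-8-yn-1-yl)benzene
Product: 19 1-[(8E)-9-iodonon-8-en-1-yl]-3,5-bis(methoxymethoxy)benzene, via alkenylzirconocene chloride 18 (not isolated)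
Conditions: Cp2Zr(H)Cl, THF, rt; then I2, 0 °C
Reagents that add atoms: iodine, II
Why: Schwartz hydrozirconation adds Zr–H syn with zirconium at the terminal carbon to give 18, and iodinolysis of the C–Zr bond proceeds with retention, so a single E-alkenyl iodide should result.

Step 12
Reactants: 19 1-[(8E)-9-iodonon-8-en-1-yl]-3,5-bis(methoxymethoxy)benzene; 10 tert-butyldimethyl{[(3S,5Z)-1-(4,4,5,5-tetramethyl-1,3,2-dioxaborolan-2-yl)oct-5-en-3-yl]oxy}silane
Product: 23 tert-butyl{[(3Z,6S,9Z)-17-[3,5-bis(methoxymethoxy)phenyl]heptadeca-3,9-dien-6-yl]oxy}dimethylsilane, via alkenyllithium 20 (not isolated), via boronate complex 21 (not isolated), via iodoboronic ester 22 (not isolated)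
Conditions: 19, t-BuLi (2 equiv), THF, −78 °C; 10 in THF, −78 °C; I2 (1.2 equiv), THF, −78 °C; NaOMe, MeOH, −78 °C → rt
Reagents that add atoms: none
Why: Iodine–lithium exchange on 19 with two equivalents of t-BuLi gives the E-alkenyllithium 20 with retention, and 20 adds to the vacant orbital on boron of 10 to give the tetracoordinate boronate 21. Iodine then attacks the electron-rich alkenyl group of 21 to form an iodonium ion, C10′ migrates from boron to C9′ anti to the breaking C–I bond (1,2-metallate shift) to give the β-iodo boronic ester 22, and methoxide adds to boron and triggers anti elimination of boron and iodide. The closest known reaction type is the Zweifel olefination of pinacol boronic esters with alkenyllithium reagents, in which anti migration followed by anti elimination turns an E-alkenyl donor stereospecifically into a Z-alkene, here C8′=C9′. No ring is closed and no new stereocentre survives the step (the two transient centres of 22 are destroyed in the elimination), while C12′, two carbons away from boron, is not involved and keeps its configuration. The step needs chemoselectivity of iodine for the anionic alkenylboronate over the isolated C14′=C15′ alkene and ring A, which the much higher nucleophilicity of 21 at −78 °C and the use of about one equivalent of iodine should secure, and it needs the carbon ligand and not an oxygen ligand to migrate, which the pinacolato group ensures.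

Step 13
Reactants: 23 tert-butyl{[(3Z,6S,9Z)-17-[3,5-bis(methoxymethoxy)phenyl]heptadeca-3,9-dien-6-yl]oxy}dimethylsilane
Product: 24 5-[(8Z,12S,14Z)-12-hydroxyheptadeca-8,14-dien-1-yl]benzene-1,3-diol
Conditions: HCl (1.25 M in MeOH), rt → 40 °C
Reagents that add atoms: none
Why: Acid-catalysed methanolysis should cleave the two aryl MOM acetals and the secondary TBS ether in one operation, and the homoallylic alcohol and the two isolated Z-alkenes have no ready acid-promoted pathway under these mild conditions.

**Compound list**

1 | but-1-yne | CCC#C | starting material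
2 | (R)-epichlorohydrin, (2R)-2-(chloromethyl)oxirane | ClC[C@H]1CO1 | starting material
3 | lithium but-1-yn-1-ide (formed in the flask) | [Li]C#CCC | intermediate
4 | (2R)-1-chlorohept-4-yn-2-ol | CCC#CC[C@@H](O)CCl | intermediate
5 | (2R,4Z)-1-chlorohept-4-en-2-ol | CC/C=C\C[C@@H](O)CCl | intermediate
6 | (2R)-2-[(2Z)-pent-2-en-1-yl]oxirane (formed in the flask) | CC/C=C\C[C@@H]1CO1 | intermediate
7 | dimethyl[(3R,5Z)-3-oxidooct-5-en-1-yl]sulfonium, zwitterion (formed in the flask) | CC/C=C\C[C@@H]([O-])CC[S+](C)C | intermediate
8 | (3R,5Z)-octa-1,5-dien-3-ol | CC/C=C\C[C@@H](O)C=C | intermediate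
9 | tert-butyldimethyl{[(3R,5Z)-octa-1,5-dien-3-yl]oxy}silane | CC/C=C\C[C@@H](O[Si](C)(C)C(C)(C)C)C=C | intermediate
10 | tert-butyldimethyl{[(3S,5Z)-1-(4,4,5,5-tetramethyl-1,3,2-dioxaborolan-2-yl)oct-5-en-3-yl]oxy}silane | CC/C=C\C[C@@H](O[Si](C)(C)C(C)(C)C)CCB1OC(C)(C)C(C)(C)O1 | intermediate
11 | 5-bromobenzene-1,3-diol | Oc1cc(O)cc(Br)c1 | starting material
12 | 1-bromo-3,5-bis(methoxymethoxy)benzene | COCOc1cc(Br)cc(OCOC)c1 | intermediate
13 | oct-7-yn-1-ol | C#CCCCCCCO | starting material
14 | 8-[3,5-bis(methoxymethoxy)phenyl]oct-7-yn-1-ol | COCOc1cc(C#CCCCCCCO)cc(OCOC)c1 | intermediate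
15 | 8-[3,5-bis(methoxymethoxy)phenyl]octan-1-ol | COCOc1cc(CCCCCCCCO)cc(OCOC)c1 | intermediate
16 | 8-[3,5-bis(methoxymethoxy)phenyl]octanal | COCOc1cc(CCCCCCCC=O)cc(OCOC)c1 | intermediate
17 | 1,3-bis(methoxymethoxy)-5-(non-8-yn-1-yl)benzene | COCOc1cc(CCCCCCCC#C)cc(OCOC)c1 | intermediate
18 | chloro{(1E)-9-[3,5-bis(methoxymethoxy)phenyl]non-1-en-1-yl}bis(cyclopentadienyl)zirconium (formed in the flask; cyclopentadienyl rings drawn sigma-bonded) | Cl[Zr](/C=C/CCCCCCCc1cc(OCOC)cc(OCOC)c1)(C1C=CC=C1)C1C=CC=C1 | intermediate
19 | 1-[(8E)-9-iodonon-8-en-1-yl]-3,5-bis(methoxymethoxy)benzene | COCOc1cc(CCCCCCC/C=C/I)cc(OCOC)c1 | intermediate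
20 | {(1E)-9-[3,5-bis(methoxymethoxy)phenyl]non-1-en-1-yl}lithium (formed in the flask) | [Li]/C=C/CCCCCCCc1cc(OCOC)cc(OCOC)c1 | intermediate
21 | lithium boronate complex of 10 and 20: boron carries the pinacolato group, C10′ of fragment 2 and the E-alkenyl group (formed in the flask) | [Li+].CC/C=C\C[C@@H](O[Si](C)(C)C(C)(C)C)CC[B-]1(/C=C/CCCCCCCc2cc(OCOC)cc(OCOC)c2)OC(C)(C)C(C)(C)O1 | intermediate
22 | β-iodo boronic ester with Bpin on C9′ and iodine on C8′ (anti adduct, formed in the flask; one of the two diastereomers that differ at both C8′ and C9′ is drawn) | CC/C=C\C[C@@H](O[Si](C)(C)C(C)(C)C)CC[C@H](B1OC(C)(C)C(C)(C)O1)[C@@H](I)CCCCCCCc1cc(OCOC)cc(OCOC)c1 | intermediate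
23 | tert-butyl{[(3Z,6S,9Z)-17-[3,5-bis(methoxymethoxy)phenyl]heptadeca-3,9-dien-6-yl]oxy}dimethylsilane | CC/C=C\C[C@@H](O[Si](C)(C)C(C)(C)C)CC/C=C\CCCCCCCc1cc(OCOC)cc(OCOC)c1 | intermediate
24 | 5-[(8Z,12S,14Z)-12-hydroxyheptadeca-8,14-dien-1-yl]benzene-1,3-diol | CC/C=C\C[C@@H](O)CC/C=C\CCCCCCCc1cc(O)cc(O)c1 | target

**Totals and risks**

Total step count: 13. Longest linear sequence: 8 steps (steps 6 to 13); the other branch is steps 1 to 5.

Steps most likely to fail:

Risk at step 12. Three processes could lower conversion: proton transfer from the C2–H of ring A (flanked by two MOM oxygens) to the alkenyllithium before it reaches boron, incomplete formation of the boronate complex, and electrophilic iodination of the isolated Z-alkene or of ring A. Partial syn elimination would erode the Z purity. The fallback sets out from 16 and 9 and comes back at 23. Aldehyde 16 is converted by Stork–Zhao olefination (Ph3P+CH2I I−, NaHMDS, THF/DMPU, −78 °C) into the Z-alkenyl iodide 1-[(8Z)-9-iodonon-8-en-1-yl]-3,5-bis(methoxymethoxy)benzene F1. Silyl ether 9 is hydroborated with 9-BBN-H (THF, rt), which should attack only the monosubstituted alkene, to give the borane 9-[(3S,5Z)-3-(tert-butyldimethylsilyloxy)oct-5-en-1-yl]-9-borabicyclo[3.3.1]nonane F2. B-alkyl Suzuki–Miyaura coupling of F1 with F2 (Pd(dppf)Cl2, AsPh3, Cs2CO3, DMF/THF/H2O, rt) forms the same C9′–C10′ bond with retention of the Z geometry and gives 23, which enters step 13.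

Risk at step 3. The epoxide may close incompletely before the ylide decays, the epoxide may isomerise under base through loss of an allylic proton at C13′, and the volatile product may be lost on isolation. The fallback sets out from 5 and comes back at 8. Chlorohydrin 5 is closed with K2CO3 in MeOH and epoxide 6 is isolated. (Phenylselanyl)methyllithium (from bis(phenylselanyl)methane and n-BuLi, THF, −78 °C) opens 6 at its CH2 to give the hydroxy selenide (3R,5Z)-1-(phenylselanyl)oct-5-en-3-ol F3. Oxidation with H2O2 (pyridine, CH2Cl2, 0 °C → rt) gives the selenoxide (3R,5Z)-1-(phenylseleninyl)oct-5-en-3-ol F4, whose syn elimination can only take a hydrogen from C11′ and therefore gives 8.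

Risk at step 5. The iridium hydride may isomerise the allylic silyl ether towards an enol ether, excess borane may also hydroborate the internal alkene, or the catalyst may be deactivated. The fallback sets out from 9 and comes back at 10. Silyl ether 9 is hydroborated with 9-BBN-H to the borane F2 described above, which is oxidised (NaOH, H2O2) to the primary alcohol (3R,5Z)-3-(tert-butyldimethylsilyloxy)oct-5-en-1-ol F5. Appel-type iodination (I2, PPh3, imidazole, CH2Cl2) gives the iodide tert-butyl{[(3R,5Z)-1-iodooct-5-en-3-yl]oxy}dimethylsilane F6. Iodine–lithium exchange (t-BuLi, Et2O, −78 °C) and trapping with 2-isopropoxy-4,4,5,5-tetramethyl-1,3,2-dioxaborolane at −78 °C gives 10; the low temperature is kept throughout to suppress cyclisation onto the alkene and silyl migration.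

Further compounds
F1 | step 12 | 1-[(8Z)-9-iodonon-8-en-1-yl]-3,5-bis(methoxymethoxy)benzene | COCOc1cc(CCCCCCC/C=C\I)cc(OCOC)c1
F2 | step 12 | 9-[(3S,5Z)-3-(tert-butyldimethylsilyloxy)oct-5-en-1-yl]-9-borabicyclo[3.3.1]nonane | CC/C=C\C[C@@H](O[Si](C)(C)C(C)(C)C)CCB1C2CCCC1CCC2
F3 | step 3 | (3R,5Z)-1-(phenylselanyl)oct-5-en-3-ol | CC/C=C\C[C@@H](O)CC[Se]c1ccccc1
F4 | step 3 | (3R,5Z)-1-(phenylseleninyl)oct-5-en-3-ol | CC/C=C\C[C@@H](O)CC[Se](=O)c1ccccc1
F5 | step 5 | (3R,5Z)-3-(tert-butyldimethylsilyloxy)oct-5-en-1-ol | CC/C=C\C[C@@H](O[Si](C)(C)C(C)(C)C)CCO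
F6 | step 5 | tert-butyl{[(3R,5Z)-1-iodooct-5-en-3-yl]oxy}dimethylsilane | CC/C=C\C[C@@H](O[Si](C)(C)C(C)(C)C)CCI
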